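**Retrosynthetic overview**
- The target is a 1-tetralone (ring A = the catechol benzene ring, ring B = the cyclohexanone ring) that carries a 4-hydroxy-8-methoxy-1-naphthyl group (rings C and D) at C4. The last step only removes two benzyl ethers.
- Ring B is the only ring built. A formal (4+2) union of a phenacyl bromide (C1, C2, C8a, C4a) with a 4-vinyl-1-naphthol (C3, C4) closes C2–C3 by radical addition and C4–C4a by an enantioselective Friedel–Crafts ring closure on a para-quinone methide. Rings A, C and D are bought.
- Enabling feature: the free hydroxyl at C4' of the naphthalene is para to C1', the carbon bonded to the stereocentre C4, so C4 can become the exocyclic carbon of a naphthoquinone methide. In ring A the oxygen at C7 is para to C4a, which makes C4a the nucleophilic carbon. The C1–C8a ketone bond, which a Friedel–Crafts acylation would place para to the C8 oxygen instead, is present from the start.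
- The vinylnaphthol comes from 1,5-dimethoxynaphthalene (formylation, O-demethylation para to the aldehyde, methylenation). The bromoketone comes from 2',3'-dihydroxyacetophenone (benzylation, bromination).

Key step: step 6

Remark: 1,5-dimethoxynaphthalene and 2',3'-dihydroxyacetophenone are taken as commercial; fac-Ir(ppy)3 is tris(2-phenylpyridinato)iridium (trivalent iridium); TRIP is 3,3'-bis(2,4,6-triisopropylphenyl)-1,1'-binaphthyl-2,2'-diyl hydrogen phosphate; which antipode of the acid leads to the (S) product is fixed in the first run of step 6.

**Step 1**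
Reactants: 1 1,5-dimethoxynaphthalene
Product: 2 4,8-dimethoxynaphthalene-1-carbaldehyde
Conditions: POCl3, DMF, toluene, 95 °C; then H2O
Reagents that add atoms: N,N-dimethylformamide, CN(C)C=O (formyl carbon); water, O (aldehyde oxygen)
Why: Vilsmeier–Haack formylation of the symmetrical diether should go para to one methoxy group, at the position peri to the other, and the formyl group deactivates the product against a second formylation.

**Step 2**
Reactants: 2 4,8-dimethoxynaphthalene-1-carbaldehyde
Product: 3 4-hydroxy-8-methoxynaphthalene-1-carbaldehyde
Conditions: NaSEt, DMF, 110 °C; then aq. HCl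
Reagents that add atoms: none
Why: Nucleophilic O-demethylation by thiolate (SN2 at the methyl group) should take the methoxy group para to the aldehyde, because only that one leaves as a naphthoxide conjugated with the formyl group, while the peri methoxy group is not conjugated.

**Step 3**
Reactants: 3 4-hydroxy-8-methoxynaphthalene-1-carbaldehyde
Product: 4 4-ethenyl-5-methoxynaphthalen-1-ol (5-methoxy-4-vinylnaphthalen-1-ol)
Conditions: Ph3PCH3Br (2.5 equiv), KOtBu (2.4 equiv), THF, 0 °C to rt; NH4Cl work-up, used at once
Reagents that add atoms: methyltriphenylphosphonium bromide, C[P+](c1ccccc1)(c1ccccc1)c1ccccc1.[Br-]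
Why: Wittig methylenation with excess non-stabilised ylide, the way 4-vinylphenols are made from unprotected 4-hydroxybenzaldehydes; the first equivalent of ylide is spent on the naphthol proton.

**Step 4**
Reactants: 5 1-(2,3-dihydroxyphenyl)ethanone
Product: 6 1-[2,3-bis(benzyloxy)phenyl]ethanone
Conditions: BnBr, K2CO3, DMF, 60 °C
Reagents that add atoms: benzyl bromide, BrCc1ccccc1
Why: Williamson ether synthesis on both phenols; warming in DMF should also alkylate the hydroxyl that is hydrogen-bonded to the ketone.

**Step 5**
Reactants: 6 1-[2,3-bis(benzyloxy)phenyl]ethanone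
Product: 7 2-bromo-1-[2,3-bis(benzyloxy)phenyl]ethanone
Conditions: CuBr2 (2 equiv), EtOAc/CHCl3, reflux
Reagents that add atoms: copper dibromide (CuBr2), Br[Cu]Br
Why: CuBr2 brominates aryl methyl ketones through the enol at the alpha carbon and is the standard reagent for doing so without bromination of alkoxy- or hydroxy-substituted rings.

**Step 6**
Reactants: 4 4-ethenyl-5-methoxynaphthalen-1-ol; 7 2-bromo-1-[2,3-bis(benzyloxy)phenyl]ethanone
Product: 9 (4S)-7,8-bis(benzyloxy)-4-(4-hydroxy-8-methoxynaphthalen-1-yl)-3,4-dihydronaphthalen-1(2H)-one, via para-quinone methide 8 (not isolated)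
Conditions: fac-Ir(ppy)3 (1 mol%), TRIP (10 mol%, antipode that gives the (S) product), Na2HPO4 (powder, 1.5 equiv), CH2Cl2, 450 nm LEDs, 0 °C, slow addition of 4
Reagents that add atoms: none
Why: Proposed new method: photoexcited fac-Ir(ppy)3 reduces 7 to the electrophilic phenacyl radical, which adds to the terminal vinyl carbon of the electron-rich styrene 4 (C2–C3 bond); the resulting 4-hydroxynaphthylmethyl radical is oxidised by the tetravalent iridium complex and gives up HBr to the solid base to form quinone methide 8, and the chiral phosphoric acid then catalyses the intramolecular Friedel–Crafts 1,6-addition of ring A to the exocyclic carbon of 8 (C4–C4a bond). The closest known reaction types are the racemic photoredox or Mn(OAc)3 radical (4+2) annulation of aryl methyl ketone derivatives with styrenes to 1-tetralones, the radical–polar crossover of para-hydroxystyrenes to para-quinone methides, and chiral phosphoric acid catalysed enantioselective 1,6-additions of arenes to para-quinone methides; their merger in one flask is new. Ring B closes in a 6-exo-trig mode with respect to the exocyclic C=C of 8, with arene carbon C4a as the nucleophile. The C4 stereocentre is set in this ring closure by the phosphate of TRIP, which is hydrogen-bonded to the oxygen of the activated quinone methide, is its only soluble counter-anion, and shields one face of the exocyclic carbon. The step needs three selectivities: regioselective radical addition (secured by the terminal alkene and benzylic stabilisation), polar rather than radical ring closure (secured by the para hydroxyl, which makes the radical very easy to oxidise, and by NaBr staying in the solid phase), and closure at C4a only (C4a is para to the C7 benzyloxy group and is the only free carbon that gives a six-membered ring).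

**Step 7**
Reactants: 9 (4S)-7,8-bis(benzyloxy)-4-(4-hydroxy-8-methoxynaphthalen-1-yl)-3,4-dihydronaphthalen-1(2H)-one
Product: 10 (4S)-7,8-dihydroxy-4-(4-hydroxy-8-methoxynaphthalen-1-yl)-3,4-dihydronaphthalen-1(2H)-one (CNP0535815.1)
Conditions: H2 (1 atm), Pd/C, EtOAc/MeOH, rt
Reagents that add atoms: none
Why: Hydrogenolysis of the two benzyl aryl ethers under neutral conditions should leave the aryl methyl ether, the tetralone carbonyl and the C4 stereocentre (not alpha to the carbonyl, no acid or base present) untouched.

**Compound list**
1 | 1,5-dimethoxynaphthalene | COc1cccc2c(OC)cccc12 | starting material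
2 | 4,8-dimethoxynaphthalene-1-carbaldehyde | COc1cccc2c(OC)ccc(C=O)c12 | intermediate
3 | 4-hydroxy-8-methoxynaphthalene-1-carbaldehyde | COc1cccc2c(O)ccc(C=O)c12 | intermediate
4 | 4-ethenyl-5-methoxynaphthalen-1-ol | COc1cccc2c(O)ccc(C=C)c12 | intermediate
5 | 1-(2,3-dihydroxyphenyl)ethanone | CC(=O)c1cccc(O)c1O | starting material
6 | 1-[2,3-bis(benzyloxy)phenyl]ethanone | CC(=O)c1cccc(OCc2ccccc2)c1OCc1ccccc1 | intermediate
7 | 2-bromo-1-[2,3-bis(benzyloxy)phenyl]ethanone | BrCC(=O)c1cccc(OCc2ccccc2)c1OCc1ccccc1 | intermediate
8 | (4E)-4-{4-[2,3-bis(benzyloxy)phenyl]-4-oxobutylidene}-5-methoxynaphthalen-1(4H)-one (para-quinone methide, not isolated) | COc1cccc2C(=O)C=C/C(=C\CCC(=O)c3cccc(OCc4ccccc4)c3OCc3ccccc3)c12 | intermediate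
9 | (4S)-7,8-bis(benzyloxy)-4-(4-hydroxy-8-methoxynaphthalen-1-yl)-3,4-dihydronaphthalen-1(2H)-one | COc1cccc2c(O)ccc([C@@H]3CCC(=O)c4c3ccc(OCc3ccccc3)c4OCc3ccccc3)c12 | intermediate
10 | (4S)-7,8-dihydroxy-4-(4-hydroxy-8-methoxynaphthalen-1-yl)-3,4-dihydronaphthalen-1(2H)-one | COc1cccc2c(O)ccc([C@@H]3CCC(=O)c4c3ccc(O)c4O)c12 | target

**Step count**
Total steps: 7. Longest linear sequence: 5 (steps 1, 2, 3, 6, 7).

**Steps most likely to fail**

1. Step 6 (proposed new method). Enantiocontrol may be lost if the ring closes through the radical or through an acid-catalysed background path outside the chiral ion pair. The vinylnaphthol may also oligomerise under acid, or be O-alkylated by the bromoketone, before the radical is trapped. The fallback sets out from 4 and 7 and comes back at 9, and takes the two bond formations apart with known chemistry. First, fac-Ir(ppy)3, Na2HPO4, CH2Cl2 and blue LEDs without any acid (the known oxidative radical addition of a phenacyl bromide to a para-hydroxystyrene) should give quinone methide 8. Ring closure with an achiral acid (BF3·OEt2, CH2Cl2, 0 °C; the known Friedel–Crafts alkylation of an alkoxyarene by a quinone methide) should then give racemic 7,8-bis(benzyloxy)-4-(4-hydroxy-8-methoxynaphthalen-1-yl)-3,4-dihydronaphthalen-1(2H)-one F1. Preparative SFC on an amylose tris(3,5-dimethylphenylcarbamate) phase should deliver 9 and, as the other fraction, (4R)-7,8-bis(benzyloxy)-4-(4-hydroxy-8-methoxynaphthalen-1-yl)-3,4-dihydronaphthalen-1(2H)-one F2.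

2. Step 3. The naphthoxide formed under the basic conditions makes the aldehyde a poor electrophile, the peri methoxy group hinders it further, and the free vinylnaphthol may polymerise on isolation. The fallback sets out from 3 and comes back at 4. Silylation (TBSCl, imidazole, DMF) should give 4-[(tert-butyldimethylsilyl)oxy]-8-methoxynaphthalene-1-carbaldehyde F3. Wittig methylenation with 1.2 equiv of ylide should give tert-butyl[(4-ethenyl-5-methoxynaphthalen-1-yl)oxy]dimethylsilane F4, a styrene that can be stored. TBAF/AcOH in THF at 0 °C just before step 6 should release 4.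

3. Step 5. Bromination may go to the electron-rich ring (para to a benzyloxy group) or twice at the alpha carbon, and the HBr formed may cleave the benzyl ether ortho to the ketone. The fallback sets out from 6 and comes back at 7. Enol silylation (TMSOTf, Et3N, CH2Cl2, 0 °C) should give ({1-[2,3-bis(benzyloxy)phenyl]ethenyl}oxy)trimethylsilane F5, which NBS in THF at −78 °C should brominate at carbon only, under neutral conditions, to 7.

**Further compounds**
F1 | step 6 | racemic 7,8-bis(benzyloxy)-4-(4-hydroxy-8-methoxynaphthalen-1-yl)-3,4-dihydronaphthalen-1(2H)-one | COc1cccc2c(O)ccc(C3CCC(=O)c4c3ccc(OCc3ccccc3)c4OCc3ccccc3)c12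
F2 | step 6 | (4R)-7,8-bis(benzyloxy)-4-(4-hydroxy-8-methoxynaphthalen-1-yl)-3,4-dihydronaphthalen-1(2H)-one | COc1cccc2c(O)ccc([C@H]3CCC(=O)c4c3ccc(OCc3ccccc3)c4OCc3ccccc3)c12
F3 | step 3 | 4-[(tert-butyldimethylsilyl)oxy]-8-methoxynaphthalene-1-carbaldehyde | COc1cccc2c(O[Si](C)(C)C(C)(C)C)ccc(C=O)c12
F4 | step 3 | tert-butyl[(4-ethenyl-5-methoxynaphthalen-1-yl)oxy]dimethylsilane | COc1cccc2c(O[Si](C)(C)C(C)(C)C)ccc(C=C)c12
F5 | step 5 | ({1-[2,3-bis(benzyloxy)phenyl]ethenyl}oxy)trimethylsilane | C=C(O[Si](C)(C)C)c1cccc(OCc2ccccc2)c1OCc1ccccc1
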